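**Retrosynthetic overview**

1. Feature: in the cyclobutane of 17 the two CO2H-bearing methines (C1, C2) are adjacent, cis to each other and on the face of the methyl groups of the quaternary carbons C3 and C4. Joining the two carboxyl carbons gives a cyclobutene fused on C1–C2, that is a bicyclo[2.2.0]hex-5-ene, the valence isomer of a cyclohexa-1,3-diene whose two sp3 carbons are C3 and C4.
2. Last disconnection: both CO2H groups come from oxidative cleavage of that etheno bridge, which is kept to the end so that C1 and C2 are not enolisable while the pyranones are built.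
3. Each 4-methoxy-3-methyl-2-pyranone: C6 from an anhydride carbonyl of 6 (taken to CHO), C2–C5 from methyl 2-methyl-3-oxobutanoate (aldol, oxidation, lactonisation, O-methylation).
4. Key disconnection: the C1–C2 bond, by photochemical disrotatory 4π closure of the cis-fused diene anhydride 5 to 6. Diene 5 comes from the Diels–Alder adduct of dimethylmaleic anhydride and butadiene (sets C3/C4 cis) by bromination and double dehydrobromination.
5. Ring order: cyclohexene (step 1), cyclohexadiene (step 3), cyclobutane plus cyclobutene (step 4), two pyranones (step 9), cyclobutene opened (step 11).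

Key step: step 4

Remark: 17 has a mirror plane (meso), so no absolute stereocontrol is needed; chiral intermediates are racemic and the stereo-SMILES show relative configuration. After step 4 no operation exceeds 50 °C, because bicyclo[2.2.0]hex-2-enes revert to cyclohexa-1,3-dienes above about 100 °C.

**Route**

Step 1
Reactants: 1 2,3-dimethylmaleic anhydride; 2 buta-1,3-diene
Product: 3 cis-1,2-dimethylcyclohex-4-ene-1,2-dicarboxylic anhydride (meso)
Conditions: 2 (excess), hydroquinone (cat.), PhMe, 180 °C, sealed autoclave
Reagents that add atoms: none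
Why: Diels–Alder reaction; the tetrasubstituted alkene of 1 is a sluggish dienophile but is known to add butadiene under forcing thermal conditions, and suprafacial addition fixes the two methyl groups (on the future C3 and C4) cis.

Step 2
Reactants: 3 cis-1,2-dimethylcyclohex-4-ene-1,2-dicarboxylic anhydride
Product: 4 trans-4,5-dibromo-cis-1,2-dimethylcyclohexane-1,2-dicarboxylic anhydride (racemic)
Conditions: Br2, CH2Cl2, 0 °C, dark
Reagents that add atoms: bromine, BrBr
Why: electrophilic anti addition of bromine through a bromonium ion gives the trans-dibromide, and the alkene is the only reactive site.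

Step 3
Reactants: 4 trans-4,5-dibromo-cis-1,2-dimethylcyclohexane-1,2-dicarboxylic anhydride
Product: 5 cis-1,2-dimethylcyclohexa-3,5-diene-1,2-dicarboxylic anhydride (meso)
Conditions: DBU (3 equiv), PhMe, 80 °C
Reagents that add atoms: none
Why: two successive anti E2 eliminations (each axial bromide has an anti-periplanar hydrogen only on the neighbouring CH2, and the second bromide is allylic after the first loss) give the conjugated 3,5-diene, which cannot aromatise or shift because C1 and C2 are quaternary, while the hindered tetrasubstituted anhydride is slow to acylate the amidine.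

Step 4
Reactants: 5 cis-1,2-dimethylcyclohexa-3,5-diene-1,2-dicarboxylic anhydride
Product: 6 2,3-dimethylbicyclo[2.2.0]hex-5-ene-2,3-dicarboxylic anhydride, anhydride ring exo (anti to C5=C6), both methyls endo (on the face of the etheno bridge), meso
Conditions: hν (254 nm, quartz), degassed Et2O (0.01 M), −10 °C; chromatography; the facial isomer is heated (PhMe, 130 °C) back to 5 and re-irradiated
Reagents that add atoms: none
Why: Excitation of the s-cis diene (about 260 nm) is followed by disrotatory 4π electrocyclisation between the diene termini C3 and C6 of 5, which forms the C3–C6 σ bond and leaves C4=C5 as a cyclobutene; the closest known reaction is the photochemical closure of cis-1,2-dihydrophthalic anhydride to bicyclo[2.2.0]hex-5-ene-2,3-dicarboxylic anhydride. The ring closed is the cyclobutane C1–C2–C3–C6 (the four-membered ring of the target), by electrocyclic disrotatory closure across the termini of a diene held s-cis in a six-membered ring. The two new stereocentres C3 and C6 must carry cis hydrogens because a cyclobutane fused to a cyclobutene can only be cis-fused, and their relation to the quaternary carbons follows from the face toward which C4=C5 folds. Periselectivity over conrotatory 6π opening is secured by the anhydride ring, since opening of the C1–C2 bond would have to place an E double bond in a nine-membered cyclic anhydride. Facial selectivity (C4=C5 on the methyl face) is only weakly biased, by the anhydride ring avoiding a syn, face-to-face relation with the new cyclobutene, so 6 is expected together with its facial isomer and is separated by chromatography. The facial isomer is not lost, because thermal ring opening of a bicyclo[2.2.0]hex-2-ene returns diene 5 for another pass.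

Step 5
Reactants: 6 2,3-dimethylbicyclo[2.2.0]hex-5-ene-2,3-dicarboxylic anhydride (methyls endo)
Product: 7 exo,exo-2,3-bis(hydroxymethyl)-endo,endo-2,3-dimethylbicyclo[2.2.0]hex-5-ene (meso)
Conditions: LiAlH4 (excess), THF, 0 to 50 °C; then H2O, filtration
Reagents that add atoms: none
Why: hydride reduction of a cyclic anhydride to the 1,4-diol; LiAlH4 does not touch the isolated cyclobutene, and the temperature stays well below that of thermal opening of the bicycle.

Step 6
Reactants: 7 exo,exo-2,3-bis(hydroxymethyl)-endo,endo-2,3-dimethylbicyclo[2.2.0]hex-5-ene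
Product: 8 endo,endo-2,3-dimethylbicyclo[2.2.0]hex-5-ene-exo,exo-2,3-dicarbaldehyde (meso)
Conditions: (COCl)2, DMSO, CH2Cl2, −78 °C; Et3N, −78 to 0 °C
Reagents that add atoms: none
Why: Swern oxidation activates both neopentyl hydroxyls before base is added, so the dialdehyde forms without lactol-to-lactone over-oxidation, and the aldehydes have no alpha hydrogen and cannot epimerise.

Step 7
Reactants: 8 endo,endo-2,3-dimethylbicyclo[2.2.0]hex-5-ene-exo,exo-2,3-dicarbaldehyde; 9 methyl 2-methyl-3-oxobutanoate
Product: 11 dimethyl 5,5'-(endo,endo-2,3-dimethylbicyclo[2.2.0]hex-5-ene-exo,exo-2,3-diyl)bis(5-hydroxy-2-methyl-3-oxopentanoate) as a mixture of diastereomers, via ketoester dianion 10 (not isolated)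
Conditions: 9 (3 equiv), NaH, THF, 0 °C; n-BuLi, 0 °C; add 8, −78 to −20 °C; AcOH
Reagents that add atoms: none
Why: aldol addition of the terminal (gamma) carbanion of the acetoacetate dianion to both formyl groups, the standard first stage of the 4-hydroxy-2-pyranone synthesis from aldehydes; the new carbinol and C2 stereocentres form without control and are erased in steps 8 and 9.

Step 8
Reactants: 11 bis-aldol adduct
Product: 12 dimethyl 5,5'-(endo,endo-2,3-dimethylbicyclo[2.2.0]hex-5-ene-exo,exo-2,3-diyl)bis(2-methyl-3,5-dioxopentanoate) (enolised beta,delta-diketo ester)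
Conditions: Dess–Martin periodinane, CH2Cl2, 0 °C to rt
Reagents that add atoms: none
Why: Dess–Martin oxidation of the secondary carbinols gives the beta,delta-diketo esters at room temperature without acid or base strong enough to disturb the bicycle.

Step 9
Reactants: 12 bis(beta,delta-diketo ester)
Product: 13 6,6'-(endo,endo-2,3-dimethylbicyclo[2.2.0]hex-5-ene-exo,exo-2,3-diyl)bis(4-hydroxy-3-methyl-2H-pyran-2-one) (meso)
Conditions: DBU, PhMe, rt; acidic work-up
Reagents that add atoms: none
Why: base-mediated lactonisation, in which the enolate oxygen of each delta-ketone attacks the methyl ester to close a six-membered ring that tautomerises to the 4-hydroxy-2-pyranone; it runs at room temperature.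

Step 10
Reactants: 13 bis(4-hydroxy-3-methyl-2-pyranone)
Product: 14 6,6'-(endo,endo-2,3-dimethylbicyclo[2.2.0]hex-5-ene-exo,exo-2,3-diyl)bis(4-methoxy-3-methyl-2H-pyran-2-one) (meso)
Conditions: Me2SO4, K2CO3, acetone, 40 °C
Reagents that add atoms: dimethyl sulfate, COS(=O)(=O)OC
Why: O-alkylation of the vinylogous acid at O4 with a hard methylating agent and carbonate in acetone, conditions that favour the 4-methoxy-2-pyranone over the 2-methoxy-4-pyranone isomer.

Step 11
Reactants: 14 bis(4-methoxy-3-methyl-2-pyranone) with intact etheno bridge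
Product: 16 3,4-dimethyl-3,4-bis(4-methoxy-3-methyl-2-oxo-2H-pyran-6-yl)cyclobutane-1,2-dicarbaldehyde (formyl groups cis and on the methyl face; crude material goes directly into step 12), via exo-cis-diol 15 (not isolated)
Conditions: OsO4 (cat.), NaIO4, 2,6-lutidine, 1,4-dioxane/H2O, 0 °C to rt
Reagents that add atoms: osmium tetroxide, O=[Os](=O)(=O)=O; sodium periodate, [Na+].[O-]I(=O)(=O)=O (renews the oxygen on osmium)
Why: Lemieux–Johnson oxidation; the strained, unconjugated cyclobutene should be osmylated from its open convex face much faster than the electron-poor pyranone double bonds, and periodate cleaves only the C5–C6 bond of the diol, so the two methines keep their configuration.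

Step 12
Reactants: 16 cis-dialdehyde
Product: 17 3,4-dimethyl-3,4-bis(4-methoxy-3-methyl-2-oxo-2H-pyran-6-yl)cyclobutane-1,2-dicarboxylic acid, both CO2H and both CH3 on one face, both pyranones on the other (meso)
Conditions: NaClO2, NaH2PO4, 2-methyl-2-butene, t-BuOH/H2O, 0 °C to rt
Reagents that add atoms: sodium chlorite, [Na+].[O-]Cl=O
Why: Pinnick oxidation at buffered pH with 2-methyl-2-butene as hypochlorite scavenger converts both aldehydes to acids without epimerising the alpha methines or chlorinating the pyranones.

**Compound list**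

1 | 2,3-dimethylmaleic anhydride | CC1=C(C)C(=O)OC1=O | starting material
2 | buta-1,3-diene | C=CC=C | starting material
3 | cis-1,2-dimethylcyclohex-4-ene-1,2-dicarboxylic anhydride (meso) | O=C1OC(=O)[C@@]2(C)CC=CC[C@]21C | intermediate
4 | trans-4,5-dibromo-cis-1,2-dimethylcyclohexane-1,2-dicarboxylic anhydride (racemic, one enantiomer drawn) | O=C1OC(=O)[C@@]2(C)C[C@H](Br)[C@@H](Br)C[C@]21C | intermediate
5 | cis-1,2-dimethylcyclohexa-3,5-diene-1,2-dicarboxylic anhydride (meso) | O=C1OC(=O)[C@@]2(C)C=CC=C[C@]21C | intermediate
6 | 2,3-dimethylbicyclo[2.2.0]hex-5-ene-2,3-dicarboxylic anhydride, anhydride exo, methyls endo (meso) | O=C1OC(=O)[C@@]2(C)[C@H]3[C@H](C=C3)[C@]21C | intermediate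
7 | exo,exo-2,3-bis(hydroxymethyl)-endo,endo-2,3-dimethylbicyclo[2.2.0]hex-5-ene | OC[C@@]1(C)[C@H]2[C@H](C=C2)[C@]1(CO)C | intermediate
8 | endo,endo-2,3-dimethylbicyclo[2.2.0]hex-5-ene-exo,exo-2,3-dicarbaldehyde | O=C[C@@]1(C)[C@H]2[C@H](C=C2)[C@]1(C=O)C | intermediate
9 | methyl 2-methyl-3-oxobutanoate | CC(=O)C(C)C(=O)OC | starting material
10 | sodium lithium 1,3-dianion of 9 | [Na+].[Li+].C=C([O-])C(C)=C([O-])OC | intermediate
11 | bis-aldol adduct, dimethyl 5,5'-(bicyclohexenediyl)bis(5-hydroxy-2-methyl-3-oxopentanoate), carbinol and C2 centres unassigned | COC(=O)C(C)C(=O)CC(O)[C@@]1(C)[C@H]2[C@H](C=C2)[C@]1(C(O)CC(=O)C(C)C(=O)OC)C | intermediate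
12 | bis(beta,delta-diketo ester), dimethyl 5,5'-(bicyclohexenediyl)bis(2-methyl-3,5-dioxopentanoate), drawn as keto form | COC(=O)C(C)C(=O)CC(=O)[C@@]1(C)[C@H]2[C@H](C=C2)[C@]1(C(=O)CC(=O)C(C)C(=O)OC)C | intermediate
13 | 6,6'-(endo,endo-2,3-dimethylbicyclo[2.2.0]hex-5-ene-exo,exo-2,3-diyl)bis(4-hydroxy-3-methyl-2H-pyran-2-one) | Oc1cc(oc(=O)c1C)[C@@]2(C)[C@H]3[C@H](C=C3)[C@]2(c4cc(O)c(C)c(=O)o4)C | intermediate
14 | 6,6'-(endo,endo-2,3-dimethylbicyclo[2.2.0]hex-5-ene-exo,exo-2,3-diyl)bis(4-methoxy-3-methyl-2H-pyran-2-one) | COc1cc(oc(=O)c1C)[C@@]2(C)[C@H]3[C@H](C=C3)[C@]2(c4cc(OC)c(C)c(=O)o4)C | intermediate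
15 | exo,cis-5,6-diol of 14 (bicyclo[2.2.0]hexane-5,6-diol, hydroxyls on the convex face) | COc1cc(oc(=O)c1C)[C@@]2(C)[C@H]3[C@H]([C@H](O)[C@@H]3O)[C@]2(c4cc(OC)c(C)c(=O)o4)C | intermediate
16 | 3,4-dimethyl-3,4-bis(4-methoxy-3-methyl-2-oxo-2H-pyran-6-yl)cyclobutane-1,2-dicarbaldehyde, formyls cis and on the methyl face | COc1cc(oc(=O)c1C)[C@@]2(C)[C@H](C=O)[C@H](C=O)[C@]2(c4cc(OC)c(C)c(=O)o4)C | intermediate
17 | 3,4-dimethyl-3,4-bis(4-methoxy-3-methyl-2-oxo-2H-pyran-6-yl)cyclobutane-1,2-dicarboxylic acid (CNP0574758.1, meso) | COc1cc([C@@]2(C)[C@H](C(=O)O)[C@H](C(=O)O)[C@@]2(C)c2cc(OC)c(C)c(=O)o2)oc(=O)c1C | target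

**Step count and risks**

Total step count: 12. Longest linear sequence: 12 steps (1 and 2 to 17; 9 enters at step 7).

Steps most likely to fail:

Step 4. What may go wrong: the C4=C5 unit folds toward the anhydride face instead of the methyl face (low or reversed facial selectivity). In addition, conrotatory opening of the C1–C2 bond followed by thermal reclosure would erode the cis relation of the methyl groups. The fallback sets out from 5 and comes back at 17; it moves the stereochemical decision from the photochemical step to a thermodynamic equilibration at the end. If irradiation gives mainly the facial isomer, 2,3-dimethylbicyclo[2.2.0]hex-5-ene-2,3-dicarboxylic anhydride with the anhydride ring on the etheno face F1, that isomer is carried through steps 5 to 12 unchanged. This gives in turn the diol F2, the dialdehyde F3, the bis-aldol adduct F4, the bis(diketo ester) F5, the bis(hydroxypyranone) F6, the bis(methoxypyranone) F7, the exo-cis-diol F8 (not isolated), the cyclobutane dialdehyde F9 and the diacid F10, which differs from 17 at both carboxyl-bearing methines. These two centres are now enolisable. Heating F10 in Ac2O with NaOAc (130 °C) closes the cyclic anhydride and lets it migrate, by enolisation of the opened mixed anhydride, from the crowded pyranone face to the methyl face, giving the cyclic anhydride of the target F11. This is the classical thermodynamic interconversion of truxinic-type acids through their anhydrides, and it is expected to favour the ring flanked by methyl over the ring flanked by two pyranones. Hydrolysis (THF/H2O, rt) then gives 17.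

Step 7. What may go wrong: after the first aldol addition the alkoxide closes onto the neighbouring formyl group, and the resulting lactolate stalls the second addition (incomplete double addition to a cis-1,4-dialdehyde). The fallback sets out from 8 and comes back at 13; it builds the pyranones at the ketone level. MeMgBr (excess, THF, −78 °C to rt) is small and can be driven to the double adduct, the bis(1-hydroxyethyl) compound F12. Dess–Martin oxidation gives the cis-diacetyl compound F13. Soft enolisation (TMSOTf, Et3N, CH2Cl2, 0 °C), which avoids a free enolate next to the second ketone, gives the bis(trimethylsilyl enol ether) F14. C-Acylation and ring closure with methylmalonyl dichloride, CC(C(=O)Cl)C(=O)Cl (Et2O, −78 °C to rt), the known pyranone annulation of silyl enol ethers with malonyl dichlorides, then gives 13.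

Step 11. What may go wrong: osmylation of the pyranone 5,6-double bonds competes with that of the cyclobutene, or the liberated cis-dialdehyde epimerises or closes to a cyclic hydrate in the buffered aqueous medium before it is oxidised. The fallback sets out from 14 and comes back at 17. The cyclobutene is ozonised (one equivalent to an indicator end point, −78 °C) in aqueous MeCN, where water intercepts the carbonyl oxide, and NaClO2 is added to the same flask so that each aldehyde is oxidised as it is released. This uses no osmium and no amine base, and no new compound is isolated.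

Further compounds
F1 | step 4 | 2,3-dimethylbicyclo[2.2.0]hex-5-ene-2,3-dicarboxylic anhydride, anhydride endo (on the etheno face), methyls exo | O=C1OC(=O)[C@]2(C)[C@H]3[C@H](C=C3)[C@@]21C
F2 | step 4 | endo,endo-2,3-bis(hydroxymethyl)-exo,exo-2,3-dimethylbicyclo[2.2.0]hex-5-ene | OC[C@]1(C)[C@H]2[C@H](C=C2)[C@@]1(CO)C
F3 | step 4 | exo,exo-2,3-dimethylbicyclo[2.2.0]hex-5-ene-endo,endo-2,3-dicarbaldehyde | O=C[C@]1(C)[C@H]2[C@H](C=C2)[C@@]1(C=O)C
F4 | step 4 | bis-aldol adduct of F3 (diastereomer mixture) | COC(=O)C(C)C(=O)CC(O)[C@]1(C)[C@H]2[C@H](C=C2)[C@@]1(C(O)CC(=O)C(C)C(=O)OC)C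
F5 | step 4 | bis(beta,delta-diketo ester) of the endo series | COC(=O)C(C)C(=O)CC(=O)[C@]1(C)[C@H]2[C@H](C=C2)[C@@]1(C(=O)CC(=O)C(C)C(=O)OC)C
F6 | step 4 | 6,6'-(exo,exo-2,3-dimethylbicyclo[2.2.0]hex-5-ene-endo,endo-2,3-diyl)bis(4-hydroxy-3-methyl-2H-pyran-2-one) | Oc1cc(oc(=O)c1C)[C@]2(C)[C@H]3[C@H](C=C3)[C@@]2(c4cc(O)c(C)c(=O)o4)C
F7 | step 4 | 6,6'-(exo,exo-2,3-dimethylbicyclo[2.2.0]hex-5-ene-endo,endo-2,3-diyl)bis(4-methoxy-3-methyl-2H-pyran-2-one) | COc1cc(oc(=O)c1C)[C@]2(C)[C@H]3[C@H](C=C3)[C@@]2(c4cc(OC)c(C)c(=O)o4)C
F8 | step 4 | exo,cis-5,6-diol of F7 | COc1cc(oc(=O)c1C)[C@]2(C)[C@H]3[C@H]([C@H](O)[C@@H]3O)[C@@]2(c4cc(OC)c(C)c(=O)o4)C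
F9 | step 4 | 3,4-dimethyl-3,4-bis(4-methoxy-3-methyl-2-oxo-2H-pyran-6-yl)cyclobutane-1,2-dicarbaldehyde, formyls cis and on the pyranone face | COc1cc(oc(=O)c1C)[C@]2(C)[C@H](C=O)[C@H](C=O)[C@@]2(c4cc(OC)c(C)c(=O)o4)C
F10 | step 4 | diastereomer of 17 with both CO2H on the pyranone face | COc1cc(oc(=O)c1C)[C@]2(C)[C@H](C(=O)O)[C@H](C(=O)O)[C@@]2(c4cc(OC)c(C)c(=O)o4)C
F11 | step 4 | cyclic anhydride of 17 (anhydride ring on the methyl face) | COc1cc(oc(=O)c1C)[C@@]2(C)[C@@H]3C(=O)OC(=O)[C@@H]3[C@]2(c4cc(OC)c(C)c(=O)o4)C
F12 | step 7 | exo,exo-2,3-bis(1-hydroxyethyl)-endo,endo-2,3-dimethylbicyclo[2.2.0]hex-5-ene (carbinol centres unassigned) | CC(O)[C@@]1(C)[C@H]2[C@H](C=C2)[C@]1(C(C)O)C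
F13 | step 7 | exo,exo-2,3-diacetyl-endo,endo-2,3-dimethylbicyclo[2.2.0]hex-5-ene | CC(=O)[C@@]1(C)[C@H]2[C@H](C=C2)[C@]1(C(C)=O)C
F14 | step 7 | bis(trimethylsilyl enol ether) of F13 | C=C(O[Si](C)(C)C)[C@@]1(C)[C@H]2[C@H](C=C2)[C@]1(C(=C)O[Si](C)(C)C)C
F0 | step 11 | none | none
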